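**Assumptions (one line):** the pivaloyl group of 15 is counted as a protecting group (prop-2-yn-1-ol core, 4 heavy atoms); the BINAP hand written in steps 3 and 11 is provisional and the antipode is used if induction is opposite; 8 and 10 are mixtures at the enolisable ester-bearing carbon, which becomes sp2 in step 6.

## Retrosynthetic overview

1. Last bond: C–O ester bond, formed by Ti-mediated opening of spiro-epoxy alcohol 22 at its CH2 by acid 14.
2. 22 ← OH-directed epoxidation ← Luche reduction ← SN2′ hydride reduction of enone lactone 19 ← Rh Pauson–Khand reaction of dienyl ynoate 18 (δ-lactone and cyclopentenone formed together) ← ene–yne metathesis with ethylene.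
3. 14 ← i-Pr coupling of dienyl triflate 11 ← two-carbon ring expansion of cis-diquinane β-keto ester 8 by acetylene insertion (5→7) ← hydrogenation ← Rh Pauson–Khand reaction of dienyne 5.
4. Ring order, acid half: cyclopentane and cyclopentenone together (step 3), then cyclopentanone → cycloheptenone (step 5). Lactone half: both rings in step 11.

## Route

**Step 1**
Reactants: 1 hexa-1,5-diyne; 2 methyl chloroformate
Product: 3 methyl hepta-2,6-diynoate
Conditions: 1 (3 equiv), n-BuLi (1 equiv), THF, −78 °C; then 2, −78 °C → rt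
Reagents that add atoms: methyl chloroformate (2), COC(=O)Cl
Why: Acylation of the mono-lithium acetylide; excess volatile diyne suppresses double acylation.

**Step 2**
Reactants: 3 methyl hepta-2,6-diynoate; 4 ethylene
Product: 5 methyl 6-methylideneoct-7-en-2-ynoate
Conditions: Grubbs II (5 mol%), ethylene (4 atm), toluene, 80 °C
Reagents that add atoms: ethylene (4), C=C
Why: Ene–yne cross-metathesis with ethylene turns only the terminal alkyne into a 2-substituted butadiene; the internal ynoate is inert.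

**Step 3**
Reactants: 5 methyl 6-methylideneoct-7-en-2-ynoate; 6 carbon monoxide
Product: 7 methyl (6aR)-6-methylidene-2-oxo-1,2,4,5,6,6a-hexahydropentalene-3-carboxylate
Conditions: [RhCl(CO)2]2 (3 mol%), (S)-BINAP (9 mol%), AgOTf (12 mol%), CO (1 atm), THF, 90 °C
Reagents that add atoms: carbon monoxide (6), [C-]#[O+]
Why: Rh(I)/BINAP asymmetric intramolecular Pauson–Khand reaction of a 1,6-enyne; only the vinyl group can close a five-membered ring, and the ligand sets C-6a.

**Step 4**
Reactants: 7 methyl (6aR)-6-methylidene-2-oxo-1,2,4,5,6,6a-hexahydropentalene-3-carboxylate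
Product: 8 methyl (3aR,4R,6aS)-4-methyl-2-oxooctahydropentalene-1-carboxylate
Conditions: H2 (1 atm), 5% Rh/Al2O3, EtOAc, rt
Reagents that add atoms: none
Why: Catalytic syn-hydrogenation; the ring-fusion alkene can only give the cis-diquinane, and H2 adds to the exocyclic methylene from the H-6a (convex) face, so the methyl ends on the concave face (all-cis).

**Step 5**
Reactants: 8 methyl (3aR,4R,6aS)-4-methyl-2-oxooctahydropentalene-1-carboxylate; 9 acetylene
Product: 10 methyl (3R,3aR,8aS)-3-methyl-5-oxo-1,2,3,3a,4,5,8,8a-octahydroazulene-8-carboxylate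
Conditions: [ReBr(CO)3(thf)]2 (2.5 mol%), BnNC (5 mol%), acetylene (1 atm), toluene, 60 °C
Reagents that add atoms: acetylene (9), C#C
Why: Proposed new method: Re-catalysed insertion of acetylene itself into the C(α)–C(=O) bond of a cyclic β-keto ester, a two-carbon ring expansion (5→7); the Re enolate carbometallates acetylene, the alkenyl–Re adds to the ring ketone to give a strained metal-bound cyclobutenolate, and retro-aldol cleavage (strain release, ester-stabilised carbanion) opens the ring without touching C-3, C-3a or C-8a; closest known reactions are the Re-catalysed insertion of terminal aryl- and alkylacetylenes into cyclic β-keto esters and the In-catalysed α-vinylation of β-keto esters with acetylene gas.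

**Step 6**
Reactants: 10 methyl (3R,3aR,8aS)-3-methyl-5-oxo-1,2,3,3a,4,5,8,8a-octahydroazulene-8-carboxylate
Product: 11 methyl (3R,3aR,8aS)-3-methyl-5-{[(trifluoromethyl)sulfonyl]oxy}-1,2,3,3a,4,8a-hexahydroazulene-8-carboxylate
Conditions: NaH, THF, 0 °C; then PhNTf2, 0 °C → rt; dilute HCl work-up
Reagents that add atoms: N-phenylbis(trifluoromethanesulfonimide), O=S(=O)(N(c1ccccc1)S(=O)(=O)C(F)(F)F)C(F)(F)F
Why: The vinylogous β-keto ester is deprotonated at the ester-bearing carbon and the extended dienolate is O-triflated, which fixes the 5,7-diene of the target.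

**Step 7**
Reactants: 11 methyl (3R,3aR,8aS)-3-methyl-5-{[(trifluoromethyl)sulfonyl]oxy}-1,2,3,3a,4,8a-hexahydroazulene-8-carboxylate; 12 isopropylmagnesium chloride
Product: 13 methyl (3R,3aR,8aS)-3-methyl-5-(propan-2-yl)-1,2,3,3a,4,8a-hexahydroazulene-8-carboxylate
Conditions: 12 (1.3 equiv), Fe(acac)3 (5 mol%), THF/NMP, −30 °C
Reagents that add atoms: isopropylmagnesium chloride (12), CC(C)[Mg]Cl
Why: Fe-catalysed cross-coupling of an alkenyl triflate with an alkyl Grignard reagent, which tolerates the ester at low temperature.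

**Step 8**
Reactants: 13 methyl (3R,3aR,8aS)-3-methyl-5-(propan-2-yl)-1,2,3,3a,4,8a-hexahydroazulene-8-carboxylate
Product: 14 (3R,3aR,8aS)-3-methyl-5-(propan-2-yl)-1,2,3,3a,4,8a-hexahydroazulene-8-carboxylic acid
Conditions: LiOH·H2O, THF/MeOH/H2O, 50 °C; then 1 M HCl
Reagents that add atoms: lithium hydroxide, [Li+].[OH-]
Why: Saponification; H-8a is not conjugated with the ester carbonyl, so the ring fusion is not epimerised.

**Step 9**
Reactants: 15 prop-2-yn-1-yl 2,2-dimethylpropanoate; 16 prop-2-yn-1-yl chloroformate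
Product: 17 prop-2-yn-1-yl 4-[(2,2-dimethylpropanoyl)oxy]but-2-ynoate
Conditions: LiHMDS (1.05 equiv), THF, −78 °C; cannulate into 16 (1.2 equiv), THF, −78 °C
Reagents that add atoms: prop-2-yn-1-yl chloroformate (16), C#CCOC(=O)Cl
Why: Acylation of a lithium acetylide (inverse addition); the pivalate has no α-hydrogen and resists the amide base.

**Step 10**
Reactants: 17 prop-2-yn-1-yl 4-[(2,2-dimethylpropanoyl)oxy]but-2-ynoate; 4 ethylene
Product: 18 2-methylidenebut-3-en-1-yl 4-[(2,2-dimethylpropanoyl)oxy]but-2-ynoate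
Conditions: Grubbs II (3 mol%), ethylene (1 atm), toluene, 80 °C
Reagents that add atoms: ethylene (4), C=C
Why: Ene–yne cross-metathesis with ethylene, which is best for terminal alkynes carrying a propargylic ester oxygen; the ynoate is inert.

**Step 11**
Reactants: 18 2-methylidenebut-3-en-1-yl 4-[(2,2-dimethylpropanoyl)oxy]but-2-ynoate; 6 carbon monoxide
Product: 19 [(4aS)-4-methylidene-1,6-dioxo-1,3,4,4a,5,6-hexahydrocyclopenta[c]pyran-7-yl]methyl 2,2-dimethylpropanoate
Conditions: [Rh(cod)Cl]2 (5 mol%), (R)-BINAP (11 mol%), AgOTf (12 mol%), CO/Ar (1:4, 1 atm), toluene, 100 °C, 0.01 M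
Reagents that add atoms: carbon monoxide (6), [C-]#[O+]
Why: Proposed new method: enantioselective Rh(I)–bisphosphine Pauson–Khand reaction of an ester-tethered 1,7-enyne, forming the δ-lactone and the cyclopentenone in one step and setting C-4a; cationic Rh binds the ynoate and the monosubstituted vinyl group, oxidative cyclisation goes through the s-cis ester rotamer (populated at 100 °C, as in ring-closing metathesis to δ-lactones), and the 1,1-disubstituted alkene, a poor 2π partner for Rh(I), stays as the exocyclic methylene; closest known reactions are the Rh(I)/BINAP Pauson–Khand reaction of ether-, sulfonamide- and malonate-tethered 1,6-enynes and the Rh-catalysed dienyl Pauson–Khand reaction.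

**Step 12**
Reactants: 19 [(4aS)-4-methylidene-1,6-dioxo-1,3,4,4a,5,6-hexahydrocyclopenta[c]pyran-7-yl]methyl 2,2-dimethylpropanoate
Product: 21 (4aR,6S,7aR)-6-hydroxy-4,7-dimethylidenehexahydrocyclopenta[c]pyran-1(3H)-one, via methylene ketone lactone 20 (not isolated)
Conditions: [(Ph3P)CuH]6 (0.17 equiv, 1.0 equiv Cu–H), toluene/THF, −40 → 0 °C; then CeCl3·7H2O, NaBH4, MeOH, −78 °C; NH4Cl work-up
Reagents that add atoms: none
Why: Conjugate hydride addition at C-7a from the H-4a face (cis fusion) and E1cB loss of pivalate from the copper enolate (overall SN2′ reduction) give the α-methylene ketone, and Luche 1,2-reduction from the convex face puts the 6-OH on the lactone side.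

**Step 13**
Reactants: 21 (4aR,6S,7aR)-6-hydroxy-4,7-dimethylidenehexahydrocyclopenta[c]pyran-1(3H)-one
Product: 22 (4aR,6S,7S,7aR)-6-hydroxy-4-methylidenehexahydro-1H-spiro[cyclopenta[c]pyran-7,2'-oxiran]-1-one
Conditions: VO(acac)2 (5 mol%), t-BuOOH (1.5 equiv), CH2Cl2, 0 °C
Reagents that add atoms: tert-butyl hydroperoxide, CC(C)(C)OO
Why: Hydroxyl-directed vanadium epoxidation delivers oxygen only to the allylic-alcohol alkene and syn to the 6-OH, which sets C-7 and leaves the 4-methylidene untouched.

**Step 14**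
Reactants: 22 (4aR,6S,7S,7aR)-6-hydroxy-4-methylidenehexahydro-1H-spiro[cyclopenta[c]pyran-7,2'-oxiran]-1-one; 14 (3R,3aR,8aS)-3-methyl-5-(propan-2-yl)-1,2,3,3a,4,8a-hexahydroazulene-8-carboxylic acid
Product: 23 nardostachysin
Conditions: Ti(Oi-Pr)4 (1.5 equiv), 14 (1.2 equiv), CH2Cl2, rt
Reagents that add atoms: none
Why: Ti(Oi-Pr)4-mediated opening of a 2,3-epoxy alcohol by a carboxylic acid at the distal, primary carbon; the C-7 oxygen is retained, giving the tertiary alcohol and the primary ester without protecting groups.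

## Compound list

1 | hexa-1,5-diyne | C#CCCC#C | starting material
2 | methyl chloroformate | COC(=O)Cl | starting material
3 | methyl hepta-2,6-diynoate | COC(=O)C#CCCC#C | intermediate
4 | ethylene | C=C | starting material
5 | methyl 6-methylideneoct-7-en-2-ynoate | COC(=O)C#CCCC(=C)C=C | intermediate
6 | carbon monoxide | [C-]#[O+] | starting material
7 | methyl (6aR)-6-methylidene-2-oxo-1,2,4,5,6,6a-hexahydropentalene-3-carboxylate | COC(=O)C1=C2CCC(=C)[C@H]2CC1=O | intermediate
8 | methyl (3aR,4R,6aS)-4-methyl-2-oxooctahydropentalene-1-carboxylate (C-1 epimers/enol) | COC(=O)C1C(=O)C[C@@H]2[C@H](C)CC[C@H]12 | intermediate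
9 | acetylene | C#C | starting material
10 | methyl (3R,3aR,8aS)-3-methyl-5-oxo-1,2,3,3a,4,5,8,8a-octahydroazulene-8-carboxylate (C-8 epimers) | COC(=O)C1C=CC(=O)C[C@@H]2[C@H](C)CC[C@H]12 | intermediate
11 | methyl (3R,3aR,8aS)-3-methyl-5-{[(trifluoromethyl)sulfonyl]oxy}-1,2,3,3a,4,8a-hexahydroazulene-8-carboxylate | COC(=O)C1=CC=C(OS(=O)(=O)C(F)(F)F)C[C@@H]2[C@H](C)CC[C@H]12 | intermediate
12 | isopropylmagnesium chloride | CC(C)[Mg]Cl | starting material
13 | methyl (3R,3aR,8aS)-3-methyl-5-(propan-2-yl)-1,2,3,3a,4,8a-hexahydroazulene-8-carboxylate | COC(=O)C1=CC=C(C(C)C)C[C@@H]2[C@H](C)CC[C@H]12 | intermediate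
14 | (3R,3aR,8aS)-3-methyl-5-(propan-2-yl)-1,2,3,3a,4,8a-hexahydroazulene-8-carboxylic acid | OC(=O)C1=CC=C(C(C)C)C[C@@H]2[C@H](C)CC[C@H]12 | intermediate
15 | prop-2-yn-1-yl 2,2-dimethylpropanoate (O-pivaloyl prop-2-yn-1-ol) | C#CCOC(=O)C(C)(C)C | starting material
16 | prop-2-yn-1-yl chloroformate | C#CCOC(=O)Cl | starting material
17 | prop-2-yn-1-yl 4-[(2,2-dimethylpropanoyl)oxy]but-2-ynoate | C#CCOC(=O)C#CCOC(=O)C(C)(C)C | intermediate
18 | 2-methylidenebut-3-en-1-yl 4-[(2,2-dimethylpropanoyl)oxy]but-2-ynoate | C=CC(=C)COC(=O)C#CCOC(=O)C(C)(C)C | intermediate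
19 | [(4aS)-4-methylidene-1,6-dioxo-1,3,4,4a,5,6-hexahydrocyclopenta[c]pyran-7-yl]methyl 2,2-dimethylpropanoate | C=C1COC(=O)C2=C(COC(=O)C(C)(C)C)C(=O)C[C@@H]12 | intermediate
20 | (4aR,7aR)-4,7-dimethylidenehexahydrocyclopenta[c]pyran-1,6-dione (cis-fused) | C=C1COC(=O)[C@@H]2[C@H]1CC(=O)C2=C | intermediate
21 | (4aR,6S,7aR)-6-hydroxy-4,7-dimethylidenehexahydrocyclopenta[c]pyran-1(3H)-one | C=C1COC(=O)[C@@H]2[C@H]1C[C@H](O)C2=C | intermediate
22 | (4aR,6S,7S,7aR)-6-hydroxy-4-methylidenehexahydro-1H-spiro[cyclopenta[c]pyran-7,2'-oxiran]-1-one | C=C1COC(=O)[C@@H]2[C@H]1C[C@H](O)[C@@]23CO3 | intermediate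
23 | nardostachysin | C=C1COC(=O)[C@@H]2[C@H]1C[C@H](O)[C@@]2(O)COC(=O)C1=CC=C(C(C)C)C[C@@H]2[C@H](C)CC[C@H]12 | target

## Step count and risks

Total step count: 14. Longest linear sequence: 9 (steps 1–8, then 14).

The three steps most likely to fail are 5, 11 and 12.

**Step 5 (acetylene insertion).** If acetylene does not insert, or stops at the α-vinyl stage, the two carbons are brought in by known chemistry starting from 8. In(OTf)3/DBU-catalysed α-vinylation with acetylene gas gives methyl (3aR,4R,6aS)-1-ethenyl-4-methyl-2-oxooctahydropentalene-1-carboxylate F1. Irradiation (300 nm, benzene) then causes the known 1,3-acyl shift of a β,γ-unsaturated ketone (α-cleavage, recombination at the vinyl terminus), giving the ring-expanded methyl (3R,3aR,8aS)-3-methyl-5-oxo-1,2,3,3a,4,5,6,8a-octahydroazulene-8-carboxylate F2. F2 is a double-bond isomer of 10 and gives the same dienolate, so NaH/PhNTf2 under the step 6 conditions brings the route back at 11.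

**Step 11 (ester-tethered Pauson–Khand reaction).** If the ester tether does not cyclise, the tether is changed to an acetal, starting from 15. LiHMDS then DMF gives 4-oxobut-2-yn-1-yl 2,2-dimethylpropanoate F3. Acid-catalysed acetalisation (PPTS, benzene, −H2O) with two equivalents of 2-methylidenebut-3-en-1-ol F4 (from prop-2-yn-1-ol and ethylene with Grubbs II) gives 4,4-bis[(2-methylidenebut-3-en-1-yl)oxy]but-2-yn-1-yl 2,2-dimethylpropanoate F5. The Rh(I)/BINAP Pauson–Khand reaction of this ether-type tether, a known substrate class, gives [(4aS)-4-methylidene-1-[(2-methylidenebut-3-en-1-yl)oxy]-6-oxo-1,3,4,4a,5,6-hexahydrocyclopenta[c]pyran-7-yl]methyl 2,2-dimethylpropanoate F6. Mild aqueous acid gives the lactol [(4aS)-1-hydroxy-4-methylidene-6-oxo-1,3,4,4a,5,6-hexahydrocyclopenta[c]pyran-7-yl]methyl 2,2-dimethylpropanoate F7, and MnO2 oxidation of this allylic lactol returns the route at 19.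

**Step 12 (SN2′ reduction and Luche reduction in one pot).** The intermediate 20 is a sarkomycin-type α-methylene ketone and may isomerise to the endocyclic enone or be over-reduced. The fallback avoids 20 by reducing the ketone first, starting from 19. CBS reduction (Me-CBS, catecholborane, −40 °C) gives [(4aS,6S)-6-hydroxy-4-methylidene-1-oxo-1,3,4,4a,5,6-hexahydrocyclopenta[c]pyran-7-yl]methyl 2,2-dimethylpropanoate F8. Pd(OAc)2/PBu3 with ammonium formate (Tsuji hydrogenolysis: hydride to the more substituted allyl terminus, exocyclic alkene) then removes the pivalate and gives 21, where the route resumes.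

Further compounds
F1 | step 5 | methyl (3aR,4R,6aS)-1-ethenyl-4-methyl-2-oxooctahydropentalene-1-carboxylate | COC(=O)C1(C=C)C(=O)C[C@@H]2[C@H](C)CC[C@H]12
F2 | step 5 | methyl (3R,3aR,8aS)-3-methyl-5-oxo-1,2,3,3a,4,5,6,8a-octahydroazulene-8-carboxylate | COC(=O)C1=CCC(=O)C[C@@H]2[C@H](C)CC[C@H]12
F3 | step 11 | 4-oxobut-2-yn-1-yl 2,2-dimethylpropanoate | O=CC#CCOC(=O)C(C)(C)C
F4 | step 11 | 2-methylidenebut-3-en-1-ol | C=CC(=C)CO
F5 | step 11 | 4,4-bis[(2-methylidenebut-3-en-1-yl)oxy]but-2-yn-1-yl 2,2-dimethylpropanoate | C=CC(=C)COC(OCC(=C)C=C)C#CCOC(=O)C(C)(C)C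
F6 | step 11 | [(4aS)-4-methylidene-1-[(2-methylidenebut-3-en-1-yl)oxy]-6-oxo-1,3,4,4a,5,6-hexahydrocyclopenta[c]pyran-7-yl]methyl 2,2-dimethylpropanoate | C=C1COC(OCC(=C)C=C)C2=C(COC(=O)C(C)(C)C)C(=O)C[C@@H]12
F7 | step 11 | [(4aS)-1-hydroxy-4-methylidene-6-oxo-1,3,4,4a,5,6-hexahydrocyclopenta[c]pyran-7-yl]methyl 2,2-dimethylpropanoate | C=C1COC(O)C2=C(COC(=O)C(C)(C)C)C(=O)C[C@@H]12
F8 | step 12 | [(4aS,6S)-6-hydroxy-4-methylidene-1-oxo-1,3,4,4a,5,6-hexahydrocyclopenta[c]pyran-7-yl]methyl 2,2-dimethylpropanoate | C=C1COC(=O)C2=C(COC(=O)C(C)(C)C)[C@@H](O)C[C@@H]12
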